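**Plan**

- The target is two 2‑aryl‑3‑hydroxymethyl‑7‑methoxy‑2,3‑dihydrobenzofurans (furan I fused to ring B, furan II fused to ring C), joined C2'(II)–C5(I), with a guaiacyl ring A on C2(I). The hard part is two remote 2,3‑trans stereo‑pairs (2R,3S,2'R,3'S) that cannot relay information to each other.
- Retrosynthesis: three CH2OH back to three CO2Me and ArOH back to ArOBn; then both C2–C3 bonds are cut at once to give an acyclic, achiral bis(aryldiazoacetate); then the two Ar–C(N2) bonds (aryl iodides); then the two ArO–CH2Ar ether bonds.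
- Forward: the chain A–CH2–O–B–CH2–O–C is joined first from O‑benzylvanillyl alcohol, 5‑iodovanillin and iodinated methyl dihydroferulate; both furan rings then arise in one operation (step 7).
- Enabling feature: in each furan ring C2 sits between O1 and an electron‑rich aryl group, so the open form is an ArO–CH2–Ar methylene with hydridic C–H bonds exactly 1,5 to C3. C3 carries a one‑carbon oxygenated group that can be an ester (the acceptor of a donor/acceptor carbene). Ring B is at once the benzyl donor for furan II and the aryl diazoacetate for furan I.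
- Stereochemistry: C2 and C2' come from a chiral Rh(II) catalyst selecting one enantiotopic C–H at each site; C3 and C3' come from thermodynamic epimerisation to 2,3‑trans (step 8).

Key step: step 7

Remark 1 (sense of induction): the S‑configured phthalimido‑carboxylate catalyst is taken to give the 2R configuration, as recalled for this catalyst family on ortho‑benzyloxy aryldiazoacetates; this assignment is from memory and should be confirmed on a model insertion, with Rh2(R‑PTTL)4 used instead if the sense is opposite.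

Remark 2 (bookkeeping): in the twofold steps 5–8 the two sites react independently and in either order, so both half‑converted compounds are numbered as non‑isolated intermediates; the aluminate stages of step 9 are not discrete neutral compounds and carry no number.

**Route**

Step 1
Reactants: 1 methyl 3-(4-hydroxy-3-methoxyphenyl)propanoate
Product: 2 methyl 3-(4-hydroxy-3-iodo-5-methoxyphenyl)propanoate
Conditions: I2, NaHCO3, THF–H2O, 0 °C to rt
Reagents that add atoms: iodine, II
Why: Electrophilic aromatic iodination through the phenoxide, whose only free ortho carbon (the other ortho carbon bears OMe, the para carbon the side chain) is far more activated than the positions governed by the methoxy group, so one regioisomer is expected.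

Step 2
Reactants: 3 4-hydroxy-3-iodo-5-methoxybenzaldehyde (5-iodovanillin); 4 [4-(benzyloxy)-3-methoxyphenyl]methanol
Product: 5 4-{[4-(benzyloxy)-3-methoxyphenyl]methoxy}-3-iodo-5-methoxybenzaldehyde
Conditions: PPh3, DIAD, THF, 0 °C to rt
Reagents that add atoms: none
Why: Mitsunobu etherification, in which the acidic iodo/formyl‑substituted phenol protonates the betaine and its phenoxide displaces the primary para‑alkoxybenzylic oxyphosphonium ion; no stereocentre is involved.

Step 3
Reactants: 5 4-{[4-(benzyloxy)-3-methoxyphenyl]methoxy}-3-iodo-5-methoxybenzaldehyde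
Product: 6 (4-{[4-(benzyloxy)-3-methoxyphenyl]methoxy}-3-iodo-5-methoxyphenyl)methanol
Conditions: NaBH4, MeOH–THF, 0 °C
Reagents that add atoms: none
Why: Chemoselective borohydride reduction of the aryl aldehyde, which should leave the aryl iodide and both benzyl ethers untouched.

Step 4
Reactants: 6 (4-{[4-(benzyloxy)-3-methoxyphenyl]methoxy}-3-iodo-5-methoxyphenyl)methanol; 2 methyl 3-(4-hydroxy-3-iodo-5-methoxyphenyl)propanoate
Product: 7 methyl 3-{4-[(4-{[4-(benzyloxy)-3-methoxyphenyl]methoxy}-3-iodo-5-methoxyphenyl)methoxy]-3-iodo-5-methoxyphenyl}propanoate (bis‑iodide A–CH2O–B–CH2O–C)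
Conditions: PPh3, DIAD, THF, 0 °C to rt
Reagents that add atoms: none
Why: Second Mitsunobu etherification, the ortho‑iodophenol 2 being acidic enough for the betaine and the para‑alkoxybenzylic oxyphosphonium ion of 6 reactive enough to be displaced by the hindered phenoxide.

Step 5
Reactants: 7 bis‑iodide
Product: 10 methyl 3-{4-[(4-{[4-(benzyloxy)-3-methoxyphenyl]methoxy}-3-methoxy-5-(2-methoxy-2-oxoethyl)phenyl)methoxy]-3-methoxy-5-(2-methoxy-2-oxoethyl)phenyl}propanoate (bis‑arylacetate), via ring-C arylacetate ring-B iodide 8 (not isolated), via ring-B arylacetate ring-C iodide 9 (not isolated)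
Conditions: BrZnCH2CO2Me (from BrCH2CO2Me, Zn, cat. TMSCl, THF), Pd(dba)2, Q‑Phos, THF, rt to 50 °C
Reagents that add atoms: methyl bromoacetate, COC(=O)CBr (used as its zinc reagent, COC(=O)C[Zn]Br)
Why: Twofold Negishi‑type α‑arylation (Pd‑catalysed coupling of an aryl iodide with a Reformatsky reagent), in which the mild zinc enolate spares the propanoate ester and transmetalates faster than aryl‑palladium can attack the neighbouring benzyl ring.

Step 6
Reactants: 10 bis‑arylacetate
Product: 13 methyl 3-{4-[(4-{[4-(benzyloxy)-3-methoxyphenyl]methoxy}-3-(1-diazo-2-methoxy-2-oxoethyl)-5-methoxyphenyl)methoxy]-3-(1-diazo-2-methoxy-2-oxoethyl)-5-methoxyphenyl}propanoate (bis‑diazo ester), via ring-C monodiazo ester 11 (not isolated), via ring-B monodiazo ester 12 (not isolated)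
Conditions: p‑ABSA, DBU, MeCN, 0 °C to rt
Reagents that add atoms: 4-acetamidobenzenesulfonyl azide (p‑ABSA), CC(=O)Nc1ccc(cc1)S(=O)(=O)N=[N+]=[N-]
Why: Regitz diazo transfer onto the two aryl‑acetate methylenes, the only C–H acids DBU can deprotonate, since the propanoate α‑CH2 is many pKa units weaker.

Step 7
Reactants: 13 bis‑diazo ester
Product: 16 methyl (2R,3S)-2-[4-(benzyloxy)-3-methoxyphenyl]-7-methoxy-5-[(2R,3S)-7-methoxy-3-(methoxycarbonyl)-5-(3-methoxy-3-oxopropyl)-2,3-dihydro-1-benzofuran-2-yl]-2,3-dihydro-1-benzofuran-3-carboxylate (cis,cis‑triester), via furan-II-closed diazo ester 14 (not isolated), via furan-I-closed diazo ester 15 (not isolated)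
Conditions: Rh2(S‑PTTL)4 (2 mol %), toluene, −60 °C, 13 added by syringe pump
Reagents that add atoms: none
Why: The catalyst extrudes N2 from each aryl diazoacetate to give a donor/acceptor rhodium carbene, which inserts through a concerted, asynchronous, hydride‑shift‑like three‑centre transition state into a C–H bond of the neighbouring ArO–CH2–Ar methylene, forming the C3–C2 and C3'–C2' bonds. The closest known reaction type is the Rh(II) phthalimido‑carboxylate‑catalysed enantioselective intramolecular C–H insertion of methyl 2-(2-benzyloxyaryl)-2-diazoacetates to cis‑2‑aryl‑2,3‑dihydrobenzofuran‑3‑carboxylates, run here at two sites of one molecule. Each dihydrofuran ring (O1–C2–C3–C3a–C7a) closes by 1,5‑C–H insertion, the carbene carbon becoming C3 and the methylene carbon C2. C2 and C2' are set by the chiral ligand wall of the catalyst, which selects one of the two enantiotopic methylene hydrogens at each site (expected R at both); C3 and C3' arise kinetically cis to the aryl group, but their configuration does not matter because step 8 equilibrates them. The step needs site selectivity, chemoselectivity against intermolecular carbene coupling, and the same facial sense at both sites: each carbene reaches only the O–CH2 ortho to it (ring B's own methylene is meta to its carbene carbon, the O‑benzyl CH2 of ring A is remote), slow addition at low temperature suppresses dimerisation, and the two sites are constitutionally alike (2‑alkoxy‑3‑methoxyaryl diazoacetate facing a para‑alkoxybenzyl methylene) and insulated from each other. Because the two events are independent, a wrong‑sense insertion at one site gives a diastereomer removable after step 8, so the enantiomeric purity of the major isomer should exceed the single‑site selectivity.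

Step 8
Reactants: 16 cis,cis‑triester
Product: 19 methyl (2R,3R)-2-[4-(benzyloxy)-3-methoxyphenyl]-7-methoxy-5-[(2R,3R)-7-methoxy-3-(methoxycarbonyl)-5-(3-methoxy-3-oxopropyl)-2,3-dihydro-1-benzofuran-2-yl]-2,3-dihydro-1-benzofuran-3-carboxylate (trans,trans‑triester), via I-trans II-cis triester 17 (not isolated), via I-cis II-trans triester 18 (not isolated)
Conditions: NaOMe (0.5 equiv), MeOH–THF, rt to 40 °C
Reagents that add atoms: none
Why: Thermodynamic epimerisation through the ester enolates at C3 and C3' only (C2–H is not acidic), which relieves the cis aryl/ester interaction so that each ring should settle into 2,3‑trans with C2 unchanged, while the benzyl ether keeps ring A from forming a phenoxide that could open the ring.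

Step 9
Reactants: 19 trans,trans‑triester
Product: 20 [(2R,3S)-2-[4-(benzyloxy)-3-methoxyphenyl]-5-[(2R,3S)-3-(hydroxymethyl)-5-(3-hydroxypropyl)-7-methoxy-2,3-dihydro-1-benzofuran-2-yl]-7-methoxy-2,3-dihydro-1-benzofuran-3-yl]methanol (O‑benzyl triol)
Conditions: LiAlH4, THF, 0 °C to rt; Rochelle salt work‑up
Reagents that add atoms: none
Why: Hydride reduction of all three methyl esters (the two ring esters to the C3 hydroxymethyl groups, the propanoate to the 3‑hydroxypropyl chain) without touching a stereocentre, the descriptor at C3 changing from R to S only through CIP priorities.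

Step 10
Reactants: 20 O‑benzyl triol
Product: 21 4-[(2R,3S)-3-(hydroxymethyl)-5-[(2R,3S)-3-(hydroxymethyl)-5-(3-hydroxypropyl)-7-methoxy-2,3-dihydro-1-benzofuran-2-yl]-7-methoxy-2,3-dihydro-1-benzofuran-2-yl]-2-methoxyphenol (CNP0599161.1)
Conditions: H2 (1 atm), 10 % Pd/C, EtOAc–MeOH, rt, stopped at one equivalent of H2
Reagents that add atoms: none
Why: Hydrogenolysis of the single unhindered primary aryl benzyl ether, which should be cleaved well before the secondary benzylic C2–O bonds embedded in the two furan rings.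

**Compound list**

1 | methyl 3-(4-hydroxy-3-methoxyphenyl)propanoate (methyl dihydroferulate) | COC(=O)CCc1ccc(O)c(OC)c1 | starting material
2 | methyl 3-(4-hydroxy-3-iodo-5-methoxyphenyl)propanoate | COC(=O)CCc1cc(I)c(O)c(OC)c1 | intermediate
3 | 4-hydroxy-3-iodo-5-methoxybenzaldehyde (5-iodovanillin) | O=Cc1cc(I)c(O)c(OC)c1 | starting material
4 | [4-(benzyloxy)-3-methoxyphenyl]methanol | OCc1ccc(OCc2ccccc2)c(OC)c1 | starting material
5 | 4-{[4-(benzyloxy)-3-methoxyphenyl]methoxy}-3-iodo-5-methoxybenzaldehyde | O=Cc1cc(I)c(OCc2ccc(OCc3ccccc3)c(OC)c2)c(OC)c1 | intermediate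
6 | (4-{[4-(benzyloxy)-3-methoxyphenyl]methoxy}-3-iodo-5-methoxyphenyl)methanol | OCc1cc(I)c(OCc2ccc(OCc3ccccc3)c(OC)c2)c(OC)c1 | intermediate
7 | bis‑iodide: methyl 3-{4-[(4-{[4-(benzyloxy)-3-methoxyphenyl]methoxy}-3-iodo-5-methoxyphenyl)methoxy]-3-iodo-5-methoxyphenyl}propanoate | COC(=O)CCc1cc(I)c(OCc2cc(I)c(OCc3ccc(OCc4ccccc4)c(OC)c3)c(OC)c2)c(OC)c1 | intermediate
8 | as 7, with the ring‑C iodine replaced by CH2CO2Me and the ring‑B iodine retained | COC(=O)CCc1cc(CC(=O)OC)c(OCc2cc(I)c(OCc3ccc(OCc4ccccc4)c(OC)c3)c(OC)c2)c(OC)c1 | intermediate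
9 | as 7, with the ring‑B iodine replaced by CH2CO2Me and the ring‑C iodine retained | COC(=O)CCc1cc(I)c(OCc2cc(CC(=O)OC)c(OCc3ccc(OCc4ccccc4)c(OC)c3)c(OC)c2)c(OC)c1 | intermediate
10 | bis‑arylacetate: as 7, with both iodines replaced by CH2CO2Me | COC(=O)CCc1cc(CC(=O)OC)c(OCc2cc(CC(=O)OC)c(OCc3ccc(OCc4ccccc4)c(OC)c3)c(OC)c2)c(OC)c1 | intermediate
11 | as 10, with C(=N2)CO2Me on ring C and CH2CO2Me on ring B | COC(=O)CCc1cc(C(=[N+]=[N-])C(=O)OC)c(OCc2cc(CC(=O)OC)c(OCc3ccc(OCc4ccccc4)c(OC)c3)c(OC)c2)c(OC)c1 | intermediate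
12 | as 10, with C(=N2)CO2Me on ring B and CH2CO2Me on ring C | COC(=O)CCc1cc(CC(=O)OC)c(OCc2cc(C(=[N+]=[N-])C(=O)OC)c(OCc3ccc(OCc4ccccc4)c(OC)c3)c(OC)c2)c(OC)c1 | intermediate
13 | bis‑diazo ester: as 10, with both ArCH2CO2Me groups converted into ArC(=N2)CO2Me | COC(=O)CCc1cc(C(=[N+]=[N-])C(=O)OC)c(OCc2cc(C(=[N+]=[N-])C(=O)OC)c(OCc3ccc(OCc4ccccc4)c(OC)c3)c(OC)c2)c(OC)c1 | intermediate
14 | methyl (2R,3S)-2-[4-{[4-(benzyloxy)-3-methoxyphenyl]methoxy}-3-(1-diazo-2-methoxy-2-oxoethyl)-5-methoxyphenyl]-7-methoxy-5-(3-methoxy-3-oxopropyl)-2,3-dihydro-1-benzofuran-3-carboxylate (furan II closed, cis) | COc1cc(COc2c(OC)cc([C@@H]3Oc4c(OC)cc(CCC(=O)OC)cc4[C@@H]3C(=O)OC)cc2C(=[N+]=[N-])C(=O)OC)ccc1OCc1ccccc1 | intermediate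
15 | methyl (2R,3S)-2-[4-(benzyloxy)-3-methoxyphenyl]-5-{[2-(1-diazo-2-methoxy-2-oxoethyl)-6-methoxy-4-(3-methoxy-3-oxopropyl)phenoxy]methyl}-7-methoxy-2,3-dihydro-1-benzofuran-3-carboxylate (furan I closed, cis) | COc1cc([C@@H]2Oc3c(OC)cc(COc4c(OC)cc(CCC(=O)OC)cc4C(=[N+]=[N-])C(=O)OC)cc3[C@@H]2C(=O)OC)ccc1OCc1ccccc1 | intermediate
16 | cis,cis‑triester (2R,3S,2'R,3'S), name as in step 7 | COc1cc([C@@H]2Oc3c(OC)cc([C@@H]4Oc5c(OC)cc(CCC(=O)OC)cc5[C@@H]4C(=O)OC)cc3[C@@H]2C(=O)OC)ccc1OCc1ccccc1 | intermediate
17 | triester with furan I trans (2R,3R) and furan II cis (2'R,3'S) | COc1cc([C@@H]2Oc3c(OC)cc([C@@H]4Oc5c(OC)cc(CCC(=O)OC)cc5[C@@H]4C(=O)OC)cc3[C@H]2C(=O)OC)ccc1OCc1ccccc1 | intermediate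
18 | triester with furan I cis (2R,3S) and furan II trans (2'R,3'R) | COc1cc([C@@H]2Oc3c(OC)cc([C@@H]4Oc5c(OC)cc(CCC(=O)OC)cc5[C@H]4C(=O)OC)cc3[C@@H]2C(=O)OC)ccc1OCc1ccccc1 | intermediate
19 | trans,trans‑triester (2R,3R,2'R,3'R), name as in step 8 | COc1cc([C@@H]2Oc3c(OC)cc([C@@H]4Oc5c(OC)cc(CCC(=O)OC)cc5[C@H]4C(=O)OC)cc3[C@H]2C(=O)OC)ccc1OCc1ccccc1 | intermediate
20 | O‑benzyl triol (2R,3S,2'R,3'S), name as in step 9 | COc1cc([C@@H]2Oc3c(OC)cc([C@@H]4Oc5c(OC)cc(CCCO)cc5[C@H]4CO)cc3[C@H]2CO)ccc1OCc1ccccc1 | intermediate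
21 | 4-[(2R,3S)-3-(hydroxymethyl)-5-[(2R,3S)-3-(hydroxymethyl)-5-(3-hydroxypropyl)-7-methoxy-2,3-dihydro-1-benzofuran-2-yl]-7-methoxy-2,3-dihydro-1-benzofuran-2-yl]-2-methoxyphenol | COc1cc([C@@H]2Oc3c(OC)cc([C@@H]4Oc5c(OC)cc(CCCO)cc5[C@H]4CO)cc3[C@H]2CO)ccc1O | target

**Step count and risks**

Total steps: 10. Longest linear sequence: 9 steps (3 or 4 → 21, steps 2–10); compound 2 enters after one step.

Steps most likely to fail:

1. Step 7. The two carbene centres may interfere (coupling between sites or between molecules), or the facial selectivity may differ at the two sites so that the diastereomers are hard to separate. The fallback closes one ring at a time, using the same reactions on single sites. It sets out from 6: Negishi–Reformatsky coupling with excess BrZnCH2CO2Me (the free hydroxyl consumes one equivalent) should give methyl 2-[2-{[4-(benzyloxy)-3-methoxyphenyl]methoxy}-5-(hydroxymethyl)-3-methoxyphenyl]acetate F1. Mitsunobu coupling of F1 with 2 should give 9, isolated this time. Diazo transfer (p‑ABSA, DBU) should give the ring‑B diazo ester with the ring‑C iodide intact F2. Insertion with Rh2(S‑PTTL)4 should give the cis furan‑I ester with the ring‑C iodide F3, where the enantiomeric purity can be raised by crystallisation. NaOMe/MeOH should give the trans furan‑I ester iodide F4. A second Negishi–Reformatsky coupling should give the trans furan‑I ester with the ring‑C arylacetate F5, and diazo transfer the trans furan‑I ester with the ring‑C diazo ester F6. The second insertion with Rh2(S‑PTTL)4 should then give 17, where the fallback comes back to the route; the conditions of step 8 convert 17 into 19.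

2. Step 5. Oxidative addition or transmetalation may be sluggish at the two ortho‑alkoxy iodides, allowing protodeiodination or palladium‑mediated arylation of the neighbouring benzyl ring. The fallback sets out from 7: copper‑catalysed arylation of methyl acetoacetate (CuI, L‑proline, Cs2CO3, DMSO, 50 °C) should give the bis(α‑aryl acetoacetate) F7. Deacylative diazo transfer (p‑ABSA, DBU, MeCN) should then give 13 directly, where the fallback comes back to the route, bypassing 10.

3. Step 4. Displacement of the oxyphosphonium ion by the hindered, doubly ortho‑substituted phenoxide may be slow, so that alkylation of the hydrazide takes over. The fallback sets out from 6: PBr3 in CH2Cl2 at 0 °C should give 1-{[4-(benzyloxy)-3-methoxyphenyl]methoxy}-4-(bromomethyl)-2-iodo-6-methoxybenzene F8. Williamson etherification of F8 with 2 (K2CO3, DMF, rt) should give 7, where the fallback comes back to the route.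

**Further compounds**

F1 | step 7 | methyl 2-[2-{[4-(benzyloxy)-3-methoxyphenyl]methoxy}-5-(hydroxymethyl)-3-methoxyphenyl]acetate | OCc1cc(CC(=O)OC)c(OCc2ccc(OCc3ccccc3)c(OC)c2)c(OC)c1
F2 | step 7 | ring‑B diazo ester with ring‑C iodide (9 with ArCH2CO2Me converted into ArC(=N2)CO2Me) | COC(=O)CCc1cc(I)c(OCc2cc(C(=[N+]=[N-])C(=O)OC)c(OCc3ccc(OCc4ccccc4)c(OC)c3)c(OC)c2)c(OC)c1
F3 | step 7 | methyl (2R,3S)-2-[4-(benzyloxy)-3-methoxyphenyl]-5-{[2-iodo-6-methoxy-4-(3-methoxy-3-oxopropyl)phenoxy]methyl}-7-methoxy-2,3-dihydro-1-benzofuran-3-carboxylate (cis) | COc1cc([C@@H]2Oc3c(OC)cc(COc4c(OC)cc(CCC(=O)OC)cc4I)cc3[C@@H]2C(=O)OC)ccc1OCc1ccccc1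
F4 | step 7 | (2R,3R)‑trans epimer of F3 | COc1cc([C@@H]2Oc3c(OC)cc(COc4c(OC)cc(CCC(=O)OC)cc4I)cc3[C@H]2C(=O)OC)ccc1OCc1ccccc1
F5 | step 7 | F4 with the ring‑C iodine replaced by CH2CO2Me | COc1cc([C@@H]2Oc3c(OC)cc(COc4c(OC)cc(CCC(=O)OC)cc4CC(=O)OC)cc3[C@H]2C(=O)OC)ccc1OCc1ccccc1
F6 | step 7 | F5 with the ring‑C ArCH2CO2Me converted into ArC(=N2)CO2Me | COc1cc([C@@H]2Oc3c(OC)cc(COc4c(OC)cc(CCC(=O)OC)cc4C(=[N+]=[N-])C(=O)OC)cc3[C@H]2C(=O)OC)ccc1OCc1ccccc1
F7 | step 5 | bis(α‑aryl acetoacetate): 7 with both iodines replaced by CH(COCH3)CO2Me | COC(=O)CCc1cc(C(C(C)=O)C(=O)OC)c(OCc2cc(C(C(C)=O)C(=O)OC)c(OCc3ccc(OCc4ccccc4)c(OC)c3)c(OC)c2)c(OC)c1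
F8 | step 4 | 1-{[4-(benzyloxy)-3-methoxyphenyl]methoxy}-4-(bromomethyl)-2-iodo-6-methoxybenzene | BrCc1cc(I)c(OCc2ccc(OCc3ccccc3)c(OC)c2)c(OC)c1
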